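**Retrosynthetic overview**

1. The last bond made is O–C4a of the dihydrofuran (hexahydrodibenzofuran numbering). C-4a is β to the ring ketone C-3 and is bonded to the quaternary C-9b, which carries the aryl ring whose ortho carbon C-5a holds the ether oxygen. Cutting O–C4a and returning C4–C4a to CH2–CH2 leaves an ortho-phenol on C-4 of a 4,4-disubstituted cyclohexanone whose two CH2CH2 arms are mirror images, an achiral macrocycle with no stereocentre.
2. Forward, an FMN-dependent ene-reductase (Old Yellow Enzyme class) run as a desaturase under O2 oxidises one enantiotopic arm to the enone, and the phenol closes the dihydrofuran by oxa-Michael addition in the same pot. This sets both stereocentres, the last ring and the final oxidation level at once, on the unprotected amine.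
3. The 20-membered macrocycle is closed before that at the aryl–CH= bond by an intramolecular Heck reaction. Its other alkene comes from a Horner–Wadsworth–Emmons union of a lactol with a spermidine-derived phosphonoacetamide/acrylamide fragment.
4. The cyclohexanone ring is made first, by double Michael addition and Dieckmann condensation on 5-bromo-1-benzofuran-2(3H)-one. The aryl lactone is a temporary ring that masks both the phenol and the future aldehyde carbon.
5. Ring order: benzene (bought) → cyclohexanone → macrocycle → dihydrofuran.

Key step: step 13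

Remark: 5-bromo-1-benzofuran-2(3H)-one (compound 1) is taken as a purchasable building block (it is the lactone of (5-bromo-2-hydroxyphenyl)acetic acid), and the enzyme of step 13 is taken from a screened panel of Old Yellow Enzyme family members.

**Route**

Step 1
Reactants: 1 5-bromo-1-benzofuran-2(3H)-one; 2 methyl acrylate (2.5 equiv)
Product: 3 dimethyl 3,3'-(5-bromo-2-oxo-2,3-dihydro-1-benzofuran-3,3-diyl)dipropanoate
Conditions: DBU (0.2 equiv), MeCN, 0 °C to rt
Reagents that add atoms: none
Why: Double Michael addition, in which the C-3 methylene (activated by the lactone carbonyl and the aryl ring) forms a stabilised enolate under catalytic amidine base and adds twice to the acrylate, with no stereocentre formed.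

Step 2
Reactants: 3 dimethyl 3,3'-(5-bromo-2-oxo-2,3-dihydro-1-benzofuran-3,3-diyl)dipropanoate
Product: 5 5-bromo-2H-spiro[1-benzofuran-3,1'-cyclohexane]-2,4'-dione, via Dieckmann keto ester 4 (not isolated)
Conditions: KOt-Bu (2.2 equiv), THF, 0 °C to rt; then 6 M HCl, AcOH, 100 °C
Reagents that add atoms: none
Why: Dieckmann condensation of the two identical propanoate arms closes the six-membered ring, and acidic ester hydrolysis and decarboxylation (during which any opened aryl lactone closes again) should give the achiral spiro ketone.

Step 3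
Reactants: 5 5-bromo-2H-spiro[1-benzofuran-3,1'-cyclohexane]-2,4'-dione
Product: 6 5-bromo-2H-dispiro[1-benzofuran-3,1'-cyclohexane-4',2''-[1,3]dioxolan]-2-one
Conditions: HOCH2CH2OH (3 equiv), TsOH·H2O (5 mol%), toluene, reflux (Dean–Stark)
Reagents that add atoms: ethylene glycol, OCCO
Why: Acid-catalysed ketalisation with azeotropic removal of water masks the ketone for the hydride step, the five-membered aryl lactone being restored under the same equilibrating conditions.

Step 4
Reactants: 6 5-bromo-2H-dispiro[1-benzofuran-3,1'-cyclohexane-4',2''-[1,3]dioxolan]-2-one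
Product: 7 5-bromo-2H-dispiro[1-benzofuran-3,1'-cyclohexane-4',2''-[1,3]dioxolan]-2-ol (racemic lactol)
Conditions: diisobutylaluminium hydride (1.2 equiv), CH2Cl2, −78 °C; aq. KNaC4H4O6
Reagents that add atoms: none
Why: Partial reduction of a lactone to a lactol, the tetrahedral aluminate being held at low temperature until hydrolysis; the lactol carbon forms as a racemate and is consumed in step 10.

Step 5
Reactants: 8 tert-butyl (4-aminobutyl)carbamate; 9 (diethoxyphosphoryl)acetic acid
Product: 10 tert-butyl {4-[2-(diethoxyphosphoryl)acetamido]butyl}carbamate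
Conditions: DIC, HOBt, CH2Cl2, 0 °C to rt
Reagents that add atoms: none
Why: Carbodiimide amide coupling through the benzotriazolyl active ester, the primary amine being the only nucleophile present.

Step 6
Reactants: 10 tert-butyl {4-[2-(diethoxyphosphoryl)acetamido]butyl}carbamate
Product: 11 diethyl {2-[(4-aminobutyl)amino]-2-oxoethyl}phosphonate hydrochloride
Conditions: 4 M HCl in dioxane, rt
Reagents that add atoms: hydrogen chloride, Cl
Why: Acidolysis of the tert-butyl carbamate, to which the phosphonate esters and the amide are inert under anhydrous HCl at room temperature.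

Step 7
Reactants: 11 diethyl {2-[(4-aminobutyl)amino]-2-oxoethyl}phosphonate hydrochloride; 12 acrylonitrile (1.05 equiv)
Product: 14 tert-butyl (2-cyanoethyl){4-[2-(diethoxyphosphoryl)acetamido]butyl}carbamate, via cyanoethylamine 13 (not isolated)
Conditions: Et3N (1.1 equiv), MeOH, 0 °C to rt; then Boc2O (1.2 equiv), rt
Reagents that add atoms: di-tert-butyl dicarbonate, CC(C)(C)OC(=O)OC(=O)OC(C)(C)C
Why: Aza-Michael addition of the primary amine to acrylonitrile stops at monoalkylation with one equivalent at room temperature, and the secondary amine is then capped as its carbamate in the same pot.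

Step 8
Reactants: 14 tert-butyl (2-cyanoethyl){4-[2-(diethoxyphosphoryl)acetamido]butyl}carbamate
Product: 15 tert-butyl (3-aminopropyl){4-[2-(diethoxyphosphoryl)acetamido]butyl}carbamate
Conditions: H2 (4 bar), Raney Ni, 7 M NH3 in MeOH, rt
Reagents that add atoms: none
Why: Catalytic hydrogenation of the nitrile to the primary amine, with ammonia suppressing secondary-amine formation and the carbamate, amide and phosphonate left untouched.

Step 9
Reactants: 15 tert-butyl (3-aminopropyl){4-[2-(diethoxyphosphoryl)acetamido]butyl}carbamate; 16 acryloyl chloride (1.05 equiv)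
Product: 17 tert-butyl (3-acrylamidopropyl){4-[2-(diethoxyphosphoryl)acetamido]butyl}carbamate
Conditions: Et3N (1.5 equiv), CH2Cl2, −20 °C
Reagents that add atoms: none
Why: N-Acylation of the primary amine by the acid chloride is much faster at low temperature than aza-Michael addition to the acrylamide being formed.

Step 10
Reactants: 7 5-bromo-2H-dispiro[1-benzofuran-3,1'-cyclohexane-4',2''-[1,3]dioxolan]-2-ol; 17 tert-butyl (3-acrylamidopropyl){4-[2-(diethoxyphosphoryl)acetamido]butyl}carbamate (1.2 equiv)
Product: 19 4-bromo-2-{8-[(E)-3-({4-[(3-acrylamidopropyl)(tert-butoxycarbonyl)amino]butyl}amino)-3-oxoprop-1-en-1-yl]-1,4-dioxaspiro[4.5]decan-8-yl}phenyl acetate, via ring-opened phenol 18 (not isolated)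
Conditions: NaH (2.2 equiv), THF, 0 °C to rt; then Ac2O (1.5 equiv), 0 °C
Reagents that add atoms: acetic anhydride, CC(=O)OC(C)=O
Why: Horner–Wadsworth–Emmons olefination of the lactol, whose sodium salt opens to the phenoxide aldehyde; the stabilised phosphonate anion and the α-quaternary aldehyde should give the (E)-acrylamide, and the liberated phenoxide is acetylated before it can add to the new alkene.

Step 11
Reactants: 19 4-bromo-2-{8-[(E)-3-({4-[(3-acrylamidopropyl)(tert-butoxycarbonyl)amino]butyl}amino)-3-oxoprop-1-en-1-yl]-1,4-dioxaspiro[4.5]decan-8-yl}phenyl acetate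
Product: 20 macrocyclic ketal acetate: 8-(2-acetoxyphenyl)-1,4-dioxaspiro[4.5]decane whose C-8 (E)-CH=CH–C(=O) group is amide-bound to the 4-aminobutyl nitrogen and whose aryl C-5 (E)-CH=CH–C(=O) group is amide-bound to the 3-aminopropyl nitrogen of N4-Boc-spermidine (20-membered bis-lactam; achiral)
Conditions: Pd(OAc)2 (0.2 equiv), P(o-tol)3 (0.5 equiv), Et3N (3 equiv), MeCN (0.002 M), 80 °C
Reagents that add atoms: none
Why: Intramolecular Mizoroki–Heck reaction, in which zerovalent palladium inserts into the aryl C–Br bond, the aryl–palladium adds to the free terminus of the only monosubstituted alkene and syn β-hydride elimination gives the (E)-cinnamamide, high dilution favouring the 20-membered ring over oligomers.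

Step 12
Reactants: 20 macrocyclic ketal acetate
Product: 21 achiral macrocyclic precursor hydrochloride: 4-(2-hydroxyphenyl)cyclohexanone whose C-4 (E)-CH=CH–C(=O) group is amide-bound to the 4-aminobutyl nitrogen and whose aryl C-5 (E)-CH=CH–C(=O) group is amide-bound to the 3-aminopropyl nitrogen of spermidine (secondary ammonium chloride)
Conditions: 3 M HCl, dioxane/H2O (2:1), 50 °C
Reagents that add atoms: water, O; hydrogen chloride, Cl
Why: Acid hydrolysis cleaves the ketal, the tert-butyl carbamate and the aryl acetate in one operation, while the secondary acrylamides and the saturated ketone are stable to aqueous acid at this temperature.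

Step 13
Reactants: 21 achiral macrocyclic precursor hydrochloride
Product: 23 (4aR,9bS)-3-oxo-1,2,3,4,4a,9b-hexahydrodibenzo[b,d]furan whose C-9b (E)-CH=CH–C(=O) group is amide-bound to the 4-aminobutyl nitrogen and whose C-8 (E)-CH=CH–C(=O) group is amide-bound to the 3-aminopropyl nitrogen of spermidine (cis-fused; target CNP0415009.1), via (S)-enone 22 (not isolated)
Conditions: ene-reductase (Old Yellow Enzyme family, FMN-dependent, no NAD(P)H added), catalase, O2 (1 atm), K2HPO4/KH2PO4 buffer pH 8.0, DMSO (10% v/v), 40 °C; then aq. K2CO3
Reagents that add atoms: none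
Why: Proposed new method: the enzyme-bound FMN, kept oxidised by O2, takes the hydride from C-β and an active-site base takes the proton from C-α of one CH2CH2 arm of the ketone (the reverse of ene-reduction), and the (S)-enone 22 is trapped at once by the ortho-phenolate in a 5-exo-trig oxa-Michael addition that closes the dihydrofuran ring. The closest known reaction types are the aerobic α,β-desaturation of cyclohexanones by Old Yellow Enzymes run in reverse, the ene-reductase desymmetrisation of 4,4-disubstituted cyclohexa-2,5-dienones (same quaternary stereocentre, reductive direction) and the spontaneous closure of 4-(2-hydroxyaryl)cyclohexenones to cis-fused hexahydrodibenzofuranones; joining them in one pot on an unprotected macrocycle is what is new. The quaternary C-9b is controlled by the enzyme, which must oxidise only the pro-S arm of the mirror-symmetric ring, and C-4a is controlled by the substrate, because the phenol tethered through C-9b reaches the enone only on the face syn to the aryl ring, so only the cis fusion can form. The step needs arm selectivity, secured by choosing among stereocomplementary family members, and it needs addition to the ring enone and not to the two acrylamides, secured by the far higher electrophilicity of the ketone-activated alkene and the reversibility of the addition. It also needs no second desaturation, which is disfavoured because the arm left in 23 is the one the enzyme has already rejected, and no reduction of any alkene, which cannot occur without a nicotinamide cofactor. The trapping pulls the uphill dehydrogenation forward and keeps the enone concentration low.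

**Compound list**

1 | 5-bromo-1-benzofuran-2(3H)-one | O=C1Cc2cc(Br)ccc2O1 | starting material
2 | methyl acrylate | C=CC(=O)OC | starting material
3 | dimethyl 3,3'-(5-bromo-2-oxo-2,3-dihydro-1-benzofuran-3,3-diyl)dipropanoate | COC(=O)CCC1(CCC(=O)OC)C(=O)Oc2ccc(Br)cc21 | intermediate
4 | methyl 5-bromo-2,4'-dioxo-2H-spiro[1-benzofuran-3,1'-cyclohexane]-3'-carboxylate (Dieckmann keto ester, racemic, not isolated) | COC(=O)C1CC2(CCC1=O)C(=O)Oc1ccc(Br)cc12 | intermediate
5 | 5-bromo-2H-spiro[1-benzofuran-3,1'-cyclohexane]-2,4'-dione | O=C1CCC2(CC1)C(=O)Oc1ccc(Br)cc12 | intermediate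
6 | 5-bromo-2H-dispiro[1-benzofuran-3,1'-cyclohexane-4',2''-[1,3]dioxolan]-2-one | O=C1Oc2ccc(Br)cc2C13CCC2(CC3)OCCO2 | intermediate
7 | 5-bromo-2H-dispiro[1-benzofuran-3,1'-cyclohexane-4',2''-[1,3]dioxolan]-2-ol (racemic lactol) | OC1Oc2ccc(Br)cc2C13CCC2(CC3)OCCO2 | intermediate
8 | tert-butyl (4-aminobutyl)carbamate | CC(C)(C)OC(=O)NCCCCN | starting material
9 | (diethoxyphosphoryl)acetic acid | CCOP(=O)(OCC)CC(=O)O | starting material
10 | tert-butyl {4-[2-(diethoxyphosphoryl)acetamido]butyl}carbamate | CCOP(=O)(OCC)CC(=O)NCCCCNC(=O)OC(C)(C)C | intermediate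
11 | diethyl {2-[(4-aminobutyl)amino]-2-oxoethyl}phosphonate hydrochloride | CCOP(=O)(OCC)CC(=O)NCCCCN.Cl | intermediate
12 | acrylonitrile | C=CC#N | starting material
13 | diethyl [2-({4-[(2-cyanoethyl)amino]butyl}amino)-2-oxoethyl]phosphonate (not isolated) | CCOP(=O)(OCC)CC(=O)NCCCCNCCC#N | intermediate
14 | tert-butyl (2-cyanoethyl){4-[2-(diethoxyphosphoryl)acetamido]butyl}carbamate | CCOP(=O)(OCC)CC(=O)NCCCCN(CCC#N)C(=O)OC(C)(C)C | intermediate
15 | tert-butyl (3-aminopropyl){4-[2-(diethoxyphosphoryl)acetamido]butyl}carbamate | CCOP(=O)(OCC)CC(=O)NCCCCN(CCCN)C(=O)OC(C)(C)C | intermediate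
16 | acryloyl chloride | C=CC(=O)Cl | starting material
17 | tert-butyl (3-acrylamidopropyl){4-[2-(diethoxyphosphoryl)acetamido]butyl}carbamate | CCOP(=O)(OCC)CC(=O)NCCCCN(CCCNC(=O)C=C)C(=O)OC(C)(C)C | intermediate
18 | tert-butyl (3-acrylamidopropyl)[4-({(E)-3-[8-(5-bromo-2-hydroxyphenyl)-1,4-dioxaspiro[4.5]decan-8-yl]prop-2-enoyl}amino)butyl]carbamate (ring-opened phenol, not isolated) | Oc1ccc(Br)cc1C1(/C=C/C(=O)NCCCCN(CCCNC(=O)C=C)C(=O)OC(C)(C)C)CCC2(CC1)OCCO2 | intermediate
19 | 4-bromo-2-{8-[(E)-3-({4-[(3-acrylamidopropyl)(tert-butoxycarbonyl)amino]butyl}amino)-3-oxoprop-1-en-1-yl]-1,4-dioxaspiro[4.5]decan-8-yl}phenyl acetate | CC(=O)Oc1ccc(Br)cc1C1(/C=C/C(=O)NCCCCN(CCCNC(=O)C=C)C(=O)OC(C)(C)C)CCC2(CC1)OCCO2 | intermediate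
20 | macrocyclic ketal acetate (N4-Boc, aryl acetate, ethylene ketal; 20-membered (E,E)-bis-lactam; achiral) | O1CCOC12CCC3(CC2)/C=C/C(=O)NCCCCN(C(=O)OC(C)(C)C)CCCNC(=O)/C=C/c2ccc(OC(C)=O)c3c2 | intermediate
21 | achiral macrocyclic precursor hydrochloride (free cyclohexanone, free phenol, secondary ammonium chloride) | O=C1CCC2(CC1)/C=C/C(=O)NCCCCNCCCNC(=O)/C=C/c1ccc(O)c2c1.Cl | intermediate
22 | (S)-4-aryl-4-alkenylcyclohex-2-enone macrocycle (free phenol, free amine; not isolated) | O=C1CC[C@]2(C=C1)/C=C/C(=O)NCCCCNCCCNC(=O)/C=C/c1ccc(O)c2c1 | intermediate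
23 | (4aR,9bS)-configured cis-fused hexahydrodibenzofuran-3-one spermidine bis-lactam (CNP0415009.1) | O=C1CC[C@]23/C=C/C(=O)NCCCCNCCCNC(=O)/C=C/c4ccc(c2c4)O[C@@H]3C1 | target

**Totals and risks**

Total step count: 13.
Longest linear sequence: 9 steps (from 8 through steps 5 to 13). The branch from 1 has 8 steps (1 to 4, then 10 to 13).

Steps most likely to fail:

Step 13 (Proposed new method). What may go wrong:
- slow turnover, because a bulky macrocycle must place a CH2 next to a quaternary carbon over the flavin;
- non-productive binding of the phenolate end of the substrate in the active site;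
- erosion of the arm selectivity;
- a second desaturation of the product.

The fallback uses known chemistry and makes the stereocentre by reduction instead of oxidation. It sets out from 20. Selective ketal hydrolysis (PPTS, acetone/H2O, 60 °C; carbamate and acetate kept) should give the N-Boc acetate cyclohexanone F1. Double dehydrogenation with 2-iodoxybenzoic acid (DMSO, 70 °C) should give the cyclohexa-2,5-dienone F2. NADPH-dependent ene-reductase reduction with glucose dehydrogenase/glucose recycling (the known desymmetrisation of 4,4-disubstituted cyclohexadienones) should reduce one enantiotopic C=C and give the (S)-enone acetate F3. K2CO3 in MeOH then removes the acetyl group, and the phenoxide closes the ring by oxa-Michael addition to give the N-Boc derivative of the target F4. CF3CO2H in CH2Cl2 removes the carbamate, and the route is rejoined at 23.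

Step 11. What may go wrong: intermolecular Heck coupling to oligomers at the dilution needed for ring closure, and loss of active zerovalent palladium over the long reaction time.

The fallback closes the macrocycle at the other alkene instead. It sets out from 7 (with 17). An intermolecular Heck reaction at normal concentration (Pd(OAc)2, P(o-tol)3, Et3N, MeCN, 80 °C) should give the lactol cinnamamide phosphonate F5. An intramolecular Horner–Wadsworth–Emmons reaction under Masamune–Roush conditions (LiCl, DBU, MeCN, 0.002 M) on the ring-opened lactol should then give the macrocyclic ketal phenol F6. Treating F6 under the conditions of step 12 rejoins the route at 21.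

Step 10. What may go wrong: incomplete opening of the hindered lactol, Michael addition of the phosphonate anion to the terminal acrylamide while the olefination is slow, and cyclisation of the phenoxide onto the new acrylamide before acetylation.

The fallback avoids the lactol and the free phenoxide. It sets out from 6. LiAlH4 (THF, 0 °C) should reduce the lactone to 4-bromo-2-[8-(hydroxymethyl)-1,4-dioxaspiro[4.5]decan-8-yl]phenol F7. Selective acetylation of the phenoxide (Ac2O, aq. NaOH/CH2Cl2, 0 °C) should give 4-bromo-2-[8-(hydroxymethyl)-1,4-dioxaspiro[4.5]decan-8-yl]phenyl acetate F8. Dess–Martin oxidation should give 4-bromo-2-(8-formyl-1,4-dioxaspiro[4.5]decan-8-yl)phenyl acetate F9. Olefination of this free aldehyde with 17 under mild Masamune–Roush conditions (LiCl, N,N-diisopropylethylamine, MeCN) rejoins the route at 19.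

**Further compounds**

F1 | step 13 | N-Boc acetate cyclohexanone macrocycle (20 without the ketal) | O=C1CCC2(CC1)/C=C/C(=O)NCCCCN(C(=O)OC(C)(C)C)CCCNC(=O)/C=C/c1ccc(OC(C)=O)c2c1
F2 | step 13 | N-Boc acetate cyclohexa-2,5-dienone macrocycle | O=C1C=CC2(C=C1)/C=C/C(=O)NCCCCN(C(=O)OC(C)(C)C)CCCNC(=O)/C=C/c1ccc(OC(C)=O)c2c1
F3 | step 13 | (S)-enone acetate (N-Boc) | O=C1CC[C@]2(C=C1)/C=C/C(=O)NCCCCN(C(=O)OC(C)(C)C)CCCNC(=O)/C=C/c1ccc(OC(C)=O)c2c1
F4 | step 13 | N-Boc derivative of the target | O=C1CC[C@]23/C=C/C(=O)NCCCCN(C(=O)OC(C)(C)C)CCCNC(=O)/C=C/c4ccc(c2c4)O[C@@H]3C1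
F5 | step 11 | lactol cinnamamide phosphonate (7 with Br replaced by the (E)-acrylamide chain of 17) | OC1Oc2ccc(/C=C/C(=O)NCCCN(CCCCNC(=O)CP(=O)(OCC)OCC)C(=O)OC(C)(C)C)cc2C13CCC2(CC3)OCCO2
F6 | step 11 | macrocyclic ketal phenol (20 without the acetyl group) | O1CCOC12CCC3(CC2)/C=C/C(=O)NCCCCN(C(=O)OC(C)(C)C)CCCNC(=O)/C=C/c2ccc(O)c3c2
F7 | step 10 | 4-bromo-2-[8-(hydroxymethyl)-1,4-dioxaspiro[4.5]decan-8-yl]phenol | OCC1(CCC2(CC1)OCCO2)c1cc(Br)ccc1O
F8 | step 10 | 4-bromo-2-[8-(hydroxymethyl)-1,4-dioxaspiro[4.5]decan-8-yl]phenyl acetate | CC(=O)Oc1ccc(Br)cc1C1(CO)CCC2(CC1)OCCO2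
F9 | step 10 | 4-bromo-2-(8-formyl-1,4-dioxaspiro[4.5]decan-8-yl)phenyl acetate | CC(=O)Oc1ccc(Br)cc1C1(C=O)CCC2(CC1)OCCO2
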